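## Retrosynthetic overview

1. Target 13 ⇐ bis-MOM ether 12 by mild acidic deprotection.
2. 12 ⇐ 2'-hydroxychalcone 9 in one flask: enantioselective 6-endo oxa-Michael closure of ring C (chalcone → (2S)-flavanone, as chalcone isomerase does), then trans-selective C3 hydroxylation of the flavanone enolate (as flavanone 3-hydroxylase does).
3. 9 ⇐ chalcone triol 8 ⇐ protecting-group-free Claisen–Schmidt condensation of ketone 6 with aldehyde 3.
4. 6 and 3 ⇐ C-prenylation of 2,4-dihydroxyacetophenone and 4-hydroxybenzaldehyde.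
5. Ring order: rings A and B are bought as arenes; ring C is the only ring formed (step 5), and both stereocentres are set there.

Abbreviations: prenyl = 3-methylbut-2-en-1-yl; MOM = methoxymethyl.

The thiourea pseudoenantiomer (quinidine- or quinine-derived) that is observed to give the (2S)-flavanone is the one used.

## Route

Step 1
Reactants: 1 4-hydroxybenzaldehyde; 2 prenyl bromide (1-bromo-3-methylbut-2-ene)
Product: 3 4-hydroxy-3-prenylbenzaldehyde
Conditions: KOH (10% aq., 1.2 equiv), 0 °C to rt, 24 h; acidify, chromatography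
Reagents that add atoms: none
Why: phenolate C-allylation (SN2) — in water the hydrogen-bonded phenoxide oxygen is shielded, so the ambident anion is alkylated at the ortho carbon (para is blocked by CHO), and the O-prenyl ether by-product is removed by chromatography.

Step 2
Reactants: 4 2,4-dihydroxyacetophenone; 5 2-methylbut-3-en-2-ol
Product: 6 1-(2,4-dihydroxy-5-prenylphenyl)ethan-1-one
Conditions: BF3·OEt2 (0.3 equiv, catalytic), 1,4-dioxane, rt, 3 h; chromatography
Reagents that add atoms: none
Why: Friedel–Crafts prenylation — BF3 ionises the tertiary allylic alcohol to the dimethylallyl cation, which attacks through its primary terminus at C5 (para to the chelated 2-OH, ortho to the 4-OH, less hindered than C3) to give the linear prenyl group; the minor 3-prenyl isomer is separated and a modest yield is accepted on cheap materials.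

Step 3
Reactants: 6 1-(2,4-dihydroxy-5-prenylphenyl)ethan-1-one; 3 4-hydroxy-3-prenylbenzaldehyde
Product: 8 (E)-1-(2,4-dihydroxy-5-prenylphenyl)-3-(4-hydroxy-3-prenylphenyl)prop-2-en-1-one, via aldolate 7 (not isolated)
Conditions: LiN(SiMe3)2 (4.5 equiv in total; 3.3 on 6, 1.2 on 3), THF, −78 °C to rt, 24 h; then AcOH, H2O
Reagents that add atoms: none
Why: Claisen–Schmidt (aldol) condensation on the lithium polyanions — the phenoxides act as their own protection, the ketone enolate adds to the aldehyde, and the aldolate eliminates on warming to the conjugated E-enone (thermodynamic geometry).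

Step 4
Reactants: 8 (E)-1-(2,4-dihydroxy-5-prenylphenyl)-3-(4-hydroxy-3-prenylphenyl)prop-2-en-1-one
Product: 9 (E)-1-[2-hydroxy-4-(methoxymethoxy)-5-prenylphenyl]-3-[4-(methoxymethoxy)-3-prenylphenyl]prop-2-en-1-one
Conditions: MOMCl (2.3 equiv), K2CO3, acetone, 0 °C to rt
Reagents that add atoms: chloromethyl methyl ether (MOMCl), COCCl
Why: Williamson-type O-alkylation of the two free phenoxides; the 2'-OH is locked in a hydrogen bond to the carbonyl and is not alkylated under weak base with limited MOMCl, so it stays free for the ring closure.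

Step 5
Reactants: 9 (E)-1-[2-hydroxy-4-(methoxymethoxy)-5-prenylphenyl]-3-[4-(methoxymethoxy)-3-prenylphenyl]prop-2-en-1-one
Product: 12 (2R,3R)-3-hydroxy-7-(methoxymethoxy)-2-[4-(methoxymethoxy)-3-prenylphenyl]-6-prenylchroman-4-one, via flavanone 10 (not isolated), via sodium enolate 11 (not isolated)
Conditions: (i) N-[3,5-bis(trifluoromethyl)phenyl]thiourea of 9-amino-9-deoxy-epi-quinidine or -epi-quinine (20 mol%, pseudoenantiomer giving the 2S flavanone), toluene, 4 Å MS, 0 °C, 72 h; (ii) THF, NaN(SiMe3)2 (1.6 equiv), −78 °C, 20 min; (iii) 3-phenyl-2-(phenylsulfonyl)oxaziridine (1.8 equiv), −78 °C, 30 min; AcOH, −78 °C; chromatography, recrystallisation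
Reagents that add atoms: 3-phenyl-2-(phenylsulfonyl)oxaziridine (Davis oxaziridine), O=S(=O)(c1ccccc1)N1OC1c1ccccc1
Why: Proposed new method: the quinuclidine nitrogen of the catalyst deprotonates the chelated 2'-OH while the thiourea hydrogen-bonds the enone carbonyl, so the phenoxide adds 6-endo-trig to one face of the E-enone (asymmetric intramolecular oxa-Michael addition) and sets C2 as S; the closest known reactions are the cinchona-thiourea cyclisation of 2'-hydroxychalcones that carry an activating α-ester (high ee) and the alkaloid-base cyclisation of plain 2'-hydroxychalcones (lower ee); because this cyclisation is reversible, the flavanone is not worked up but deprotonated at −78 °C, where E1cB ring opening of the enolate is slow, and hydroxylated by the N-sulfonyloxaziridine (Davis enolate oxidation) on the face anti to the 2-aryl group, which gives the 2,3-trans (3R) ketol and locks C2, with recrystallisation of 12 to raise the ee.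

Step 6
Reactants: 12 (2R,3R)-3-hydroxy-7-(methoxymethoxy)-2-[4-(methoxymethoxy)-3-prenylphenyl]-6-prenylchroman-4-one
Product: 13 Lespeflorin B1, (2R,3R)-3,7-dihydroxy-2-(4-hydroxy-3-prenylphenyl)-6-prenylchroman-4-one
Conditions: HCl (1 M in MeOH), 40 °C, 1–2 h; NaHCO3 work-up
Reagents that add atoms: none
Why: acid-catalysed acetal exchange removes both MOM groups; no phenoxide is formed, so C2 cannot open through a quinone methide, and the low temperature and short time keep the trans-ketol and the ortho-prenylphenols intact (no chroman formation).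

## Compound list

1 | 4-hydroxybenzaldehyde | O=Cc1ccc(O)cc1 | starting material
2 | prenyl bromide (1-bromo-3-methylbut-2-ene) | CC(C)=CCBr | starting material
3 | 4-hydroxy-3-(3-methylbut-2-en-1-yl)benzaldehyde | CC(C)=CCc1cc(C=O)ccc1O | intermediate
4 | 2,4-dihydroxyacetophenone | CC(=O)c1ccc(O)cc1O | starting material
5 | 2-methylbut-3-en-2-ol | C=CC(C)(C)O | starting material
6 | 1-[2,4-dihydroxy-5-(3-methylbut-2-en-1-yl)phenyl]ethan-1-one | CC(=O)c1cc(CC=C(C)C)c(O)cc1O | intermediate
7 | aldol adduct, 1-(2,4-dihydroxy-5-prenylphenyl)-3-hydroxy-3-(4-hydroxy-3-prenylphenyl)propan-1-one (racemic; present in the flask as its lithium salt) | CC(C)=CCc1cc(C(O)CC(=O)c2cc(CC=C(C)C)c(O)cc2O)ccc1O | intermediate (not isolated)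
8 | (E)-1-(2,4-dihydroxy-5-prenylphenyl)-3-(4-hydroxy-3-prenylphenyl)prop-2-en-1-one | CC(C)=CCc1cc(/C=C/C(=O)c2cc(CC=C(C)C)c(O)cc2O)ccc1O | intermediate
9 | (E)-1-[2-hydroxy-4-(methoxymethoxy)-5-prenylphenyl]-3-[4-(methoxymethoxy)-3-prenylphenyl]prop-2-en-1-one | COCOc1ccc(/C=C/C(=O)c2cc(CC=C(C)C)c(OCOC)cc2O)cc1CC=C(C)C | intermediate
10 | (2S)-7-(methoxymethoxy)-2-[4-(methoxymethoxy)-3-prenylphenyl]-6-prenylchroman-4-one | CC(C)=CCc1cc([C@H]2Oc3cc(OCOC)c(CC=C(C)C)cc3C(=O)C2)ccc1OCOC | intermediate (not isolated)
11 | sodium (2S)-7-(methoxymethoxy)-2-[4-(methoxymethoxy)-3-prenylphenyl]-6-prenyl-2H-chromen-4-olate | CC(C)=CCc1cc([C@H]2Oc3cc(OCOC)c(CC=C(C)C)cc3C([O-])=C2)ccc1OCOC.[Na+] | intermediate (not isolated)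
12 | (2R,3R)-3-hydroxy-7-(methoxymethoxy)-2-[4-(methoxymethoxy)-3-prenylphenyl]-6-prenylchroman-4-one | CC(C)=CCc1cc([C@H]2Oc3cc(OCOC)c(CC=C(C)C)cc3C(=O)[C@@H]2O)ccc1OCOC | intermediate
13 | Lespeflorin B1, (2R,3R)-3,7-dihydroxy-2-[4-hydroxy-3-(3-methylbut-2-en-1-yl)phenyl]-6-(3-methylbut-2-en-1-yl)chroman-4-one | CC(C)=CCc1cc([C@H]2Oc3cc(O)c(CC=C(C)C)cc3C(=O)[C@@H]2O)ccc1O | target

## Step count and risks

Total steps: 6. Longest linear sequence: 5 steps (4 → 6 → 8 → 9 → 12 → 13, or equally 1 → 3 → 8 → 9 → 12 → 13).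

Most likely to fail, in order:

Step 5 is the main risk. The doubly alkoxy-substituted chalcone is a weak Michael acceptor, so the catalytic cyclisation may be slow or only moderately enantioselective, and the enolate may partly ring-open before it is oxidised. The fallback sets out from 9 and comes back at 13. The chelated phenol of 9 is capped (NaH, MOMCl, DMF, 0 °C) to give the tris-MOM chalcone (E)-1-[2,4-bis(methoxymethoxy)-5-prenylphenyl]-3-[4-(methoxymethoxy)-3-prenylphenyl]prop-2-en-1-one F1. Juliá–Colonna epoxidation (poly-L-leucine, urea–H2O2, DBU, THF; the nucleophilic peroxide does not touch the prenyl alkenes) gives the epoxy ketone [2,4-bis(methoxymethoxy)-5-prenylphenyl][(2R,3S)-3-[4-(methoxymethoxy)-3-prenylphenyl]oxiran-2-yl]methanone F2. Methanolic HCl then removes the three MOM groups, and the freed 2'-phenol opens the epoxide at the benzylic carbon with inversion. C3 is fixed by the epoxidation and the ring closes trans, giving 13 directly.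

Step 2 is the next risk: the Friedel–Crafts prenylation gives a mixture of 5- and 3-prenyl isomers in low yield. The fallback sets out from 4 and comes back at 6, with the position fixed by a halogen. Bromination (NBS, MeCN, 0 °C) gives 1-(5-bromo-2,4-dihydroxyphenyl)ethan-1-one F3. Double protection (NaH, MOMCl, DMF) gives 1-[5-bromo-2,4-bis(methoxymethoxy)phenyl]ethan-1-one F4. Suzuki–Miyaura coupling with prenylboronic acid pinacol ester (PdCl2[1,1'-bis(diphenylphosphino)ferrocene], K3PO4, THF–H2O, 65 °C, chosen for the linear product) gives 1-[2,4-bis(methoxymethoxy)-5-prenylphenyl]ethan-1-one F5. Methanolic HCl then returns 6.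

Step 3 is the third risk: the lithium phenoxide of aldehyde 3 is a deactivated electrophile, and the polyanions may be poorly soluble. The fallback sets out from 6 and 3 and comes back at 9; it protects before condensing and uses the classical hydroxide condensation. Ketone 6 is protected selectively at the non-chelated phenol (MOMCl, K2CO3, acetone) to give 1-[2-hydroxy-4-(methoxymethoxy)-5-prenylphenyl]ethan-1-one F6. Aldehyde 3 is protected likewise to give 4-(methoxymethoxy)-3-prenylbenzaldehyde F7. Condensation of the two (KOH, EtOH–H2O, rt) gives 9 directly, so step 4 is no longer needed.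

## Further compounds

F1 | step 5 | (E)-1-[2,4-bis(methoxymethoxy)-5-prenylphenyl]-3-[4-(methoxymethoxy)-3-prenylphenyl]prop-2-en-1-one | COCOc1ccc(/C=C/C(=O)c2cc(CC=C(C)C)c(OCOC)cc2OCOC)cc1CC=C(C)C
F2 | step 5 | [2,4-bis(methoxymethoxy)-5-prenylphenyl][(2R,3S)-3-[4-(methoxymethoxy)-3-prenylphenyl]oxiran-2-yl]methanone | COCOc1cc(OCOC)c(CC=C(C)C)cc1C(=O)[C@@H]2O[C@H]2c3ccc(OCOC)c(CC=C(C)C)c3
F3 | step 2 | 1-(5-bromo-2,4-dihydroxyphenyl)ethan-1-one | CC(=O)c1cc(Br)c(O)cc1O
F4 | step 2 | 1-[5-bromo-2,4-bis(methoxymethoxy)phenyl]ethan-1-one | CC(=O)c1cc(Br)c(OCOC)cc1OCOC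
F5 | step 2 | 1-[2,4-bis(methoxymethoxy)-5-prenylphenyl]ethan-1-one | CC(=O)c1cc(CC=C(C)C)c(OCOC)cc1OCOC
F6 | step 3 | 1-[2-hydroxy-4-(methoxymethoxy)-5-prenylphenyl]ethan-1-one | CC(=O)c1cc(CC=C(C)C)c(OCOC)cc1O
F7 | step 3 | 4-(methoxymethoxy)-3-prenylbenzaldehyde | COCOc1ccc(C=O)cc1CC=C(C)C
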